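**Plan**

1. Locants: pyrrolo[1,2-a]azepine N4, C3, C5–C9, C9a; right-hand lactone Cα (bears CH3), Cβ (CH2), Cγ (O-bearing, attached to C3); furofuranone O1', C2' (CH3), C3' (attached to C9), C3a', C6' (CH3), C6a'.
2. Retrosynthesis: (i) amine from the C5 lactam; (ii) right-hand lactone cut at Cα–Cβ and O–Cγ to a C3 vinyl group plus methylmalonic acid (its second CO2H is an activating group, lost later by decarboxylation); (iii) furofuranone cut at O1'–C6a' (oxa-Michael), at the butenolide C=C (metathesis) and at C3a'–vinyl; (iv) azepinone cut at N–C5 (lactamization) and C7–C8 (nitro-Michael); (v) C9–C3' cut (enamine Michael) to a nitroalkene from trans-5-vinylprolinal and (S)-3-(benzyloxy)butanal.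
3. Forward order: pyrrolidine (N-Boc methyl L-pyroglutamate, vinyl added trans) → C9–C3' bond → chain to C5 → azepinone ring → butenolide → tetrahydrofuran ring (bicyclic lactone) → right-hand lactone (key step) → decarboxylation → lactam to amine.
4. Stereochemistry: C9a from L-pyroglutamate; C3 by trans addition to the N-acyliminium ion; C2' from ethyl (S)-3-hydroxybutanoate; C3' and C9 from the diarylprolinol silyl ether catalyst; C3a' by chelation control; C6a' by the cis ring fusion and C6' by convex-face protonation; Cγ from the C3 centre in the key step; Cα by protonation anti to the Cγ substituent.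
5. Enabling feature: the right-hand lactone is a propionate unit, O–C(=O)–CαH(CH3), bridging the two carbons Cβ–Cγ that hang on C3 of the pyrrolidine ring. Cβ–Cγ is a terminal vinyl group in disguise. Cα (enol carbon) and Cβ (alkene terminus) are both donor carbons, so they are joined by one-electron oxidation, and the Cγ radical next to the lactam nitrogen is closed onto the same carboxylate.

Key step: step 15

**Route**

Step 1
Reactants: 1 1-tert-butyl 2-methyl (2S)-5-oxopyrrolidine-1,2-dicarboxylate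
Product: 3 1-tert-butyl 2-methyl (2S)-5-methoxypyrrolidine-1,2-dicarboxylate, via hemiaminal 2 (not isolated)
Conditions: LiBEt3H, THF, −78 °C; then MeOH, p-TsOH (cat.), rt
Reagents that add atoms: methanol (CO)
Why: Chemoselective hydride reduction of the carbamate-activated lactam carbonyl gives the hemiaminal, and acid-catalysed exchange with methanol gives the N,O-acetal (N-acyliminium precursor); the C5 epimer mixture is of no consequence.

Step 2
Reactants: 3 1-tert-butyl 2-methyl (2S)-5-methoxypyrrolidine-1,2-dicarboxylate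
Product: 4 1-tert-butyl 2-methyl (2S,5S)-5-ethenylpyrrolidine-1,2-dicarboxylate
Conditions: CH2=CHMgBr, CuBr·SMe2, BF3·OEt2, Et2O/THF, −78 → −30 °C
Reagents that add atoms: vinylmagnesium bromide (C=C[Mg]Br)
Why: BF3·OEt2 ionizes the N,O-acetal to the N-acyliminium ion and the vinylcopper reagent adds anti to the C2 ester (the known trans selectivity of organocopper–BF3 additions to 5-alkoxyprolinates), which sets the future C3 trans to C9a.

Step 3
Reactants: 4 1-tert-butyl 2-methyl (2S,5S)-5-ethenylpyrrolidine-1,2-dicarboxylate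
Product: 5 tert-butyl (2S,5S)-2-ethenyl-5-formylpyrrolidine-1-carboxylate
Conditions: i-Bu2AlH (DIBAL-H), toluene, −78 °C; Rochelle salt work-up
Reagents that add atoms: none
Why: Low-temperature half-reduction of the methyl ester through the stable aluminium hemiacetal (prolinal-type reduction) should give the N-Boc α-amino aldehyde without epimerization.

Step 4
Reactants: 5 tert-butyl (2S,5S)-2-ethenyl-5-formylpyrrolidine-1-carboxylate
Product: 8 tert-butyl (2S,5S)-2-ethenyl-5-[(E)-2-nitroethenyl]pyrrolidine-1-carboxylate, via nitroaldol 6 (not isolated), via mesylate 7 (not isolated)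
Conditions: CH3NO2, Et3N (cat.), THF, 0 °C; then MsCl, Et3N, CH2Cl2, −20 → 0 °C
Reagents that add atoms: nitromethane (C[N+](=O)[O-])
Why: Henry reaction followed by mesylation and E1cB elimination should give the thermodynamically preferred (E)-nitroalkene; the carbinol centre is destroyed.

Step 5
Reactants: 9 ethyl (3S)-3-hydroxybutanoate
Product: 10 ethyl (3S)-3-(benzyloxy)butanoate
Conditions: benzyl 2,2,2-trichloroacetimidate, TfOH (cat.), cyclohexane/CH2Cl2, 0 °C → rt
Reagents that add atoms: benzyl 2,2,2-trichloroacetimidate (ClC(Cl)(Cl)C(=N)OCc1ccccc1)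
Why: Acid-catalysed imidate O-benzylation avoids the basic conditions that would cause β-elimination of the β-hydroxy ester; the benzyl ether is chosen because it chelates (step 12) and survives TFA (step 10).

Step 6
Reactants: 10 ethyl (3S)-3-(benzyloxy)butanoate
Product: 11 (3S)-3-(benzyloxy)butanal
Conditions: i-Bu2AlH (DIBAL-H), CH2Cl2, −78 °C
Reagents that add atoms: none
Why: Half-reduction of the ester at low temperature gives the β-benzyloxy aldehyde with the chiral-pool centre (future C2') untouched.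

Step 7
Reactants: 8 tert-butyl (2S,5S)-2-ethenyl-5-[(E)-2-nitroethenyl]pyrrolidine-1-carboxylate; 11 (3S)-3-(benzyloxy)butanal
Product: 13 tert-butyl (2S,5S)-2-[(2S,3S,4S)-4-(benzyloxy)-3-(hydroxymethyl)-1-nitropentan-2-yl]-5-ethenylpyrrolidine-1-carboxylate, via nitro aldehyde 12 (not isolated)
Conditions: (R)-2-[diphenyl(trimethylsilyloxy)methyl]pyrrolidine (20 mol %), 4-nitrophenol (20 mol %), toluene, 0 °C → rt; then NaBH4, MeOH, 0 °C
Reagents that add atoms: none
Why: Enamine-catalysed Michael addition of an aldehyde to a nitroalkene: the (E)-enamine of 11 attacks through the acyclic synclinal transition state on the face left open by the catalyst's bulky diphenyl(silyloxy)methyl group, giving the syn adduct, so both new centres (C3' and C9) are catalyst-controlled with the (R)-catalyst as the enantiomer of the required sense; NaBH4 then reduces the epimerizable aldehyde in the same flask.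

Step 8
Reactants: 13 tert-butyl (2S,5S)-2-[(2S,3S,4S)-4-(benzyloxy)-3-(hydroxymethyl)-1-nitropentan-2-yl]-5-ethenylpyrrolidine-1-carboxylate
Product: 14 methyl 7-(benzyloxy)-5-[(2S,5S)-1-(tert-butoxycarbonyl)-5-ethenylpyrrolidin-2-yl]-6-(hydroxymethyl)-4-nitrooctanoate
Conditions: methyl acrylate, DBU (0.2 equiv), MeCN, 0 °C
Reagents that add atoms: methyl acrylate (C=CC(=O)OC)
Why: Base-catalysed Michael addition of the nitronate to the acrylate builds C7–C8 and brings in C5–C7; the branched C9 neighbour should suppress double addition, and the new C8 centre is irrelevant because the nitro group is removed in step 9.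

Step 9
Reactants: 14 methyl 7-(benzyloxy)-5-[(2S,5S)-1-(tert-butoxycarbonyl)-5-ethenylpyrrolidin-2-yl]-6-(hydroxymethyl)-4-nitrooctanoate
Product: 15 methyl (5R,6S,7S)-7-(benzyloxy)-5-[(2S,5S)-1-(tert-butoxycarbonyl)-5-ethenylpyrrolidin-2-yl]-6-(hydroxymethyl)octanoate
Conditions: Bu3SnH, AIBN, toluene, 110 °C
Reagents that add atoms: none
Why: Radical denitration of a secondary nitroalkane (tin-radical addition to the nitro group, C–N homolysis, hydrogen-atom transfer); cyclization of the C8 radical onto the vinyl group would have to bridge the trans-2,5-disubstituted pyrrolidine and is geometrically excluded.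

Step 10
Reactants: 15 methyl (5R,6S,7S)-7-(benzyloxy)-5-[(2S,5S)-1-(tert-butoxycarbonyl)-5-ethenylpyrrolidin-2-yl]-6-(hydroxymethyl)octanoate
Product: 17 (3S,9R,9aS)-9-[(2S,3S)-3-(benzyloxy)-1-hydroxybutan-2-yl]-3-ethenyloctahydro-5H-pyrrolo[1,2-a]azepin-5-one, via amino ester 16 (not isolated)
Conditions: TFA, CH2Cl2, 0 °C → rt; concentrate; then Et3N, 2-hydroxypyridine (cat.), toluene, 100 °C
Reagents that add atoms: none
Why: Acidolysis of the Boc group and bifunctionally catalysed aminolysis of the methyl ester by the pyrrolidine nitrogen (7-exo-trig lactamization) should close the azepinone; the benzyl ether and the vinyl group are inert to TFA.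

Step 11
Reactants: 17 (3S,9R,9aS)-9-[(2S,3S)-3-(benzyloxy)-1-hydroxybutan-2-yl]-3-ethenyloctahydro-5H-pyrrolo[1,2-a]azepin-5-one
Product: 18 (2R,3S)-3-(benzyloxy)-2-[(3S,9R,9aS)-3-ethenyl-5-oxooctahydro-1H-pyrrolo[1,2-a]azepin-9-yl]butanal
Conditions: Dess–Martin periodinane, NaHCO3, CH2Cl2, 0 °C → rt; used crude
Reagents that add atoms: none
Why: Buffered Dess–Martin oxidation of the primary alcohol is non-epimerizing for the α-branched aldehyde and leaves lactam, ether and alkene untouched.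

Step 12
Reactants: 18 (2R,3S)-3-(benzyloxy)-2-[(3S,9R,9aS)-3-ethenyl-5-oxooctahydro-1H-pyrrolo[1,2-a]azepin-9-yl]butanal
Product: 20 (3S,4R,5S)-5-(benzyloxy)-4-[(3S,9R,9aS)-3-ethenyl-5-oxooctahydro-1H-pyrrolo[1,2-a]azepin-9-yl]hex-1-en-3-yl 2-methylprop-2-enoate, via magnesium alkoxide 19 (not isolated)
Conditions: MgBr2·OEt2, CH2Cl2, −78 °C; CH2=CHMgBr; then methacryloyl chloride, DMAP (cat.), −78 → 0 °C
Reagents that add atoms: vinylmagnesium bromide (C=C[Mg]Br); methacryloyl chloride (CC(=C)C(=O)Cl)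
Why: Chelation-controlled Grignard addition (Cram chelate): magnesium bridges the aldehyde and β-benzyloxy oxygens in a six-membered chelate whose two ring substituents (the C9 appendage and the C2' methyl) lie on the same face, so the vinyl group adds from the opposite face and sets C3a'; the alkoxide is acylated in the same flask.

Step 13
Reactants: 20 (3S,4R,5S)-5-(benzyloxy)-4-[(3S,9R,9aS)-3-ethenyl-5-oxooctahydro-1H-pyrrolo[1,2-a]azepin-9-yl]hex-1-en-3-yl 2-methylprop-2-enoate
Product: 21 (5S)-5-[(1R,2S)-2-(benzyloxy)-1-[(3S,9R,9aS)-3-ethenyl-5-oxooctahydro-1H-pyrrolo[1,2-a]azepin-9-yl]propyl]-3-methylfuran-2(5H)-one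
Conditions: second-generation Grubbs catalyst RuCl2(=CHPh)(PCy3)(H2IMes) (10 mol %), toluene (2 mM), 80 °C
Reagents that add atoms: none
Why: Ring-closing metathesis of the allyl methacrylate unit gives the α-methylbutenolide; the C3 vinyl group cannot close a ring with either alkene because that would bridge the trans-disubstituted pyrrolidine, and high dilution should suppress cross-metathesis.

Step 14
Reactants: 21 (5S)-5-[(1R,2S)-2-(benzyloxy)-1-[(3S,9R,9aS)-3-ethenyl-5-oxooctahydro-1H-pyrrolo[1,2-a]azepin-9-yl]propyl]-3-methylfuran-2(5H)-one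
Product: 23 (2S,3R,3aR,6S,6aR)-3-[(3S,9R,9aS)-3-ethenyl-5-oxooctahydro-1H-pyrrolo[1,2-a]azepin-9-yl]-2,6-dimethylhexahydrofuro[3,2-b]furan-5-one, via hydroxy butenolide 22 (not isolated)
Conditions: BCl3, CH2Cl2, −78 °C; MeOH quench; then DBU (0.1 equiv), CH2Cl2, −40 °C, short time; AcOH quench
Reagents that add atoms: none
Why: BCl3 cleaves the benzyl ether and the freed C2' hydroxyl adds to the butenolide β-carbon (5-exo-trig oxa-Michael), which can only give the cis-fused bicycle (C6a'); the enolate should be protonated from the convex face, placing the C6' methyl on the concave face as required, and the cold, brief, catalytic-base conditions are chosen to avoid equilibration.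

Step 15
Reactants: 23 (2S,3R,3aR,6S,6aR)-3-[(3S,9R,9aS)-3-ethenyl-5-oxooctahydro-1H-pyrrolo[1,2-a]azepin-9-yl]-2,6-dimethylhexahydrofuro[3,2-b]furan-5-one; 24 methylmalonic acid
Product: 25 (5S)-5-[(3S,9R,9aS)-9-[(2S,3R,3aR,6S,6aR)-2,6-dimethyl-5-oxohexahydrofuro[3,2-b]furan-3-yl]-5-oxooctahydro-1H-pyrrolo[1,2-a]azepin-3-yl]-3-methyl-2-oxooxolane-3-carboxylic acid
Conditions: Mn(OAc)3·2H2O (2.5 equiv), 24 (5 equiv), KOAc, AcOH, 60 °C, N2
Reagents that add atoms: none
Why: Mn(OAc)3 oxidizes the manganese enolate of methylmalonic acid to the electrophilic radical •C(CH3)(CO2H)2, which adds to the terminal CH2 of the C3 vinyl group (Cα–Cβ bond) and gives a secondary radical at Cγ that is still bound to manganese through its carboxylate; a second Mn(OAc)3 oxidizes this radical in the inner sphere while the carboxylate oxygen is transferred to Cγ (O–Cγ bond). The closest known reaction type is the manganese triacetate γ-lactone annulation of terminal alkenes with malonic acids and other α-activated carboxylic acids. The lactone ring closes in a five-membered exo-type ligand transfer of the carboxylate oxygen onto the radical carbon, the only ring size the tether Cα–Cβ–Cγ allows. Cγ is set under substrate control by C3: allylic 1,3-strain with the C5 lactam carbonyl keeps the side chain pseudo-axial with H3 eclipsing Cβ, and the manganese carboxylate, which can bind the lactam oxygen, should deliver its oxygen to the radical face syn to the planar lactam nitrogen and anti to the ring CH2 (C2), which is the threo N/O arrangement of the target, whereas the quaternary Cα formed here is stereochemically irrelevant because step 16 resets it. The step needs regioselectivity (attack at CH2, secured by the terminal alkene), chemoselectivity (only the malonic acid, far more acidic than the lactone and lactam α-CH, is enolized by trivalent manganese at 60 °C, and the product has no α-hydrogen left) and freedom from free-cation chemistry (1,2-hydride shift to an N-acyliminium ion, capture by the lactam oxygen), which the inner-sphere oxidation and the non-basic amide nitrogen are expected to secure.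

Step 16
Reactants: 25 (5S)-5-[(3S,9R,9aS)-9-[(2S,3R,3aR,6S,6aR)-2,6-dimethyl-5-oxohexahydrofuro[3,2-b]furan-3-yl]-5-oxooctahydro-1H-pyrrolo[1,2-a]azepin-3-yl]-3-methyl-2-oxooxolane-3-carboxylic acid
Product: 26 (2S,3R,3aR,6S,6aR)-2,6-dimethyl-3-[(3S,9R,9aS)-3-[(2S,4S)-4-methyl-5-oxooxolan-2-yl]-5-oxooctahydro-1H-pyrrolo[1,2-a]azepin-9-yl]hexahydrofuro[3,2-b]furan-5-one
Conditions: DMSO, 120 °C
Reagents that add atoms: none
Why: Thermal decarboxylation of the malonic half-acid removes the activating carboxyl through the lactone enol, which should be protonated on the face anti to the bulky Cγ substituent to give the cis-2,4-disubstituted lactone under kinetic control; the neutral conditions leave C6' untouched.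

Step 17
Reactants: 26 (2S,3R,3aR,6S,6aR)-2,6-dimethyl-3-[(3S,9R,9aS)-3-[(2S,4S)-4-methyl-5-oxooxolan-2-yl]-5-oxooctahydro-1H-pyrrolo[1,2-a]azepin-9-yl]hexahydrofuro[3,2-b]furan-5-one
Product: 27 (2S,3R,3aR,6S,6aR)-2,6-dimethyl-3-[(3S,9R,9aS)-3-[(2S,4S)-4-methyl-5-oxooxolan-2-yl]octahydro-1H-pyrrolo[1,2-a]azepin-9-yl]hexahydrofuro[3,2-b]furan-5-one
Conditions: RhH(CO)(PPh3)3 (5 mol %), Ph2SiH2, THF, rt; aqueous work-up
Reagents that add atoms: none
Why: Rhodium-catalysed hydrosilylation reduces the tertiary lactam to the amine (through the O-silyl hemiaminal and iminium ion), a reaction type known to spare γ-lactones; no stereocentre is touched.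

**Compound list**

1 | 1-tert-butyl 2-methyl (2S)-5-oxopyrrolidine-1,2-dicarboxylate (N-Boc methyl L-pyroglutamate) | COC(=O)[C@@H]1CCC(=O)N1C(=O)OC(C)(C)C | starting material
2 | 1-tert-butyl 2-methyl (2S)-5-hydroxypyrrolidine-1,2-dicarboxylate (C5 epimers) | COC(=O)[C@@H]1CCC(O)N1C(=O)OC(C)(C)C | intermediate
3 | 1-tert-butyl 2-methyl (2S)-5-methoxypyrrolidine-1,2-dicarboxylate (C5 epimers) | COC(=O)[C@@H]1CCC(OC)N1C(=O)OC(C)(C)C | intermediate
4 | 1-tert-butyl 2-methyl (2S,5S)-5-ethenylpyrrolidine-1,2-dicarboxylate (trans) | O=C(OC(C)(C)C)N1[C@H](C(=O)OC)CC[C@H]1C=C | intermediate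
5 | tert-butyl (2S,5S)-2-ethenyl-5-formylpyrrolidine-1-carboxylate | O=C(OC(C)(C)C)N1[C@H](C=O)CC[C@H]1C=C | intermediate
6 | tert-butyl (2S,5S)-2-ethenyl-5-(1-hydroxy-2-nitroethyl)pyrrolidine-1-carboxylate (carbinol epimers) | O=C(OC(C)(C)C)N1[C@H](C(O)C[N+](=O)[O-])CC[C@H]1C=C | intermediate
7 | tert-butyl (2S,5S)-2-ethenyl-5-[1-(methylsulfonyloxy)-2-nitroethyl]pyrrolidine-1-carboxylate | O=C(OC(C)(C)C)N1[C@H](C(OS(C)(=O)=O)C[N+](=O)[O-])CC[C@H]1C=C | intermediate
8 | tert-butyl (2S,5S)-2-ethenyl-5-[(E)-2-nitroethenyl]pyrrolidine-1-carboxylate | O=C(OC(C)(C)C)N1[C@H](/C=C/[N+](=O)[O-])CC[C@H]1C=C | intermediate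
9 | ethyl (3S)-3-hydroxybutanoate | CCOC(=O)C[C@H](C)O | starting material
10 | ethyl (3S)-3-(benzyloxy)butanoate | CCOC(=O)C[C@H](C)OCc1ccccc1 | intermediate
11 | (3S)-3-(benzyloxy)butanal | O=CC[C@H](C)OCc1ccccc1 | intermediate
12 | tert-butyl (2S,5S)-2-[(2S,3R,4S)-4-(benzyloxy)-3-formyl-1-nitropentan-2-yl]-5-ethenylpyrrolidine-1-carboxylate | C[C@H](OCc1ccccc1)[C@H](C=O)[C@@H](C[N+](=O)[O-])[C@@H]1CC[C@@H](C=C)N1C(=O)OC(C)(C)C | intermediate
13 | tert-butyl (2S,5S)-2-[(2S,3S,4S)-4-(benzyloxy)-3-(hydroxymethyl)-1-nitropentan-2-yl]-5-ethenylpyrrolidine-1-carboxylate | C[C@H](OCc1ccccc1)[C@H](CO)[C@@H](C[N+](=O)[O-])[C@@H]1CC[C@@H](C=C)N1C(=O)OC(C)(C)C | intermediate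
14 | methyl 7-(benzyloxy)-5-[(2S,5S)-1-(tert-butoxycarbonyl)-5-ethenylpyrrolidin-2-yl]-6-(hydroxymethyl)-4-nitrooctanoate (C4 epimers; C5, C6, C7 as in 13) | C[C@H](OCc1ccccc1)[C@H](CO)[C@@H](C(CCC(=O)OC)[N+](=O)[O-])[C@@H]1CC[C@@H](C=C)N1C(=O)OC(C)(C)C | intermediate
15 | methyl (5R,6S,7S)-7-(benzyloxy)-5-[(2S,5S)-1-(tert-butoxycarbonyl)-5-ethenylpyrrolidin-2-yl]-6-(hydroxymethyl)octanoate | C[C@H](OCc1ccccc1)[C@H](CO)[C@@H](CCCC(=O)OC)[C@@H]1CC[C@@H](C=C)N1C(=O)OC(C)(C)C | intermediate
16 | methyl (5R,6S,7S)-7-(benzyloxy)-5-[(2S,5S)-5-ethenylpyrrolidin-2-yl]-6-(hydroxymethyl)octanoate | C[C@H](OCc1ccccc1)[C@H](CO)[C@@H](CCCC(=O)OC)[C@@H]1CC[C@@H](C=C)N1 | intermediate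
17 | (3S,9R,9aS)-9-[(2S,3S)-3-(benzyloxy)-1-hydroxybutan-2-yl]-3-ethenyloctahydro-5H-pyrrolo[1,2-a]azepin-5-one | C[C@H](OCc1ccccc1)[C@H](CO)[C@H]1CCCC(=O)N2[C@H]1CC[C@H]2C=C | intermediate
18 | (2R,3S)-3-(benzyloxy)-2-[(3S,9R,9aS)-3-ethenyl-5-oxooctahydro-1H-pyrrolo[1,2-a]azepin-9-yl]butanal | C[C@H](OCc1ccccc1)[C@H](C=O)[C@H]1CCCC(=O)N2[C@H]1CC[C@H]2C=C | intermediate
19 | bromomagnesium (3S,4R,5S)-5-(benzyloxy)-4-[(3S,9R,9aS)-3-ethenyl-5-oxooctahydro-1H-pyrrolo[1,2-a]azepin-9-yl]hex-1-en-3-olate | C[C@H](OCc1ccccc1)[C@H]([C@@H](O[Mg]Br)C=C)[C@H]1CCCC(=O)N2[C@H]1CC[C@H]2C=C | intermediate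
20 | (3S,4R,5S)-5-(benzyloxy)-4-[(3S,9R,9aS)-3-ethenyl-5-oxooctahydro-1H-pyrrolo[1,2-a]azepin-9-yl]hex-1-en-3-yl 2-methylprop-2-enoate | C[C@H](OCc1ccccc1)[C@H]([C@@H](OC(=O)C(C)=C)C=C)[C@H]1CCCC(=O)N2[C@H]1CC[C@H]2C=C | intermediate
21 | (5S)-5-[(1R,2S)-2-(benzyloxy)-1-[(3S,9R,9aS)-3-ethenyl-5-oxooctahydro-1H-pyrrolo[1,2-a]azepin-9-yl]propyl]-3-methylfuran-2(5H)-one | C[C@H](OCc1ccccc1)[C@H]([C@H]1OC(=O)C(C)=C1)[C@H]1CCCC(=O)N2[C@H]1CC[C@H]2C=C | intermediate
22 | (5S)-5-[(1R,2S)-1-[(3S,9R,9aS)-3-ethenyl-5-oxooctahydro-1H-pyrrolo[1,2-a]azepin-9-yl]-2-hydroxypropyl]-3-methylfuran-2(5H)-one | C[C@H](O)[C@H]([C@H]1OC(=O)C(C)=C1)[C@H]1CCCC(=O)N2[C@H]1CC[C@H]2C=C | intermediate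
23 | (2S,3R,3aR,6S,6aR)-3-[(3S,9R,9aS)-3-ethenyl-5-oxooctahydro-1H-pyrrolo[1,2-a]azepin-9-yl]-2,6-dimethylhexahydrofuro[3,2-b]furan-5-one | C[C@@H]1O[C@H]2[C@H](OC(=O)[C@H]2C)[C@@H]1[C@H]1CCCC(=O)N2[C@H]1CC[C@H]2C=C | intermediate
24 | methylmalonic acid (2-methylpropanedioic acid) | CC(C(=O)O)C(=O)O | starting material
25 | (5S)-5-[(3S,9R,9aS)-9-[(2S,3R,3aR,6S,6aR)-2,6-dimethyl-5-oxohexahydrofuro[3,2-b]furan-3-yl]-5-oxooctahydro-1H-pyrrolo[1,2-a]azepin-3-yl]-3-methyl-2-oxooxolane-3-carboxylic acid (both epimers at the quaternary carbon) | C[C@@H]1O[C@H]2[C@H](OC(=O)[C@H]2C)[C@@H]1[C@H]1CCCC(=O)N2[C@H]1CC[C@H]2[C@@H]1CC(C)(C(=O)O)C(=O)O1 | intermediate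
26 | (2S,3R,3aR,6S,6aR)-2,6-dimethyl-3-[(3S,9R,9aS)-3-[(2S,4S)-4-methyl-5-oxooxolan-2-yl]-5-oxooctahydro-1H-pyrrolo[1,2-a]azepin-9-yl]hexahydrofuro[3,2-b]furan-5-one | C[C@@H]1O[C@H]2[C@H](OC(=O)[C@H]2C)[C@@H]1[C@H]1CCCC(=O)N2[C@H]1CC[C@H]2[C@@H]1C[C@H](C)C(=O)O1 | intermediate
27 | (2S,3R,3aR,6S,6aR)-2,6-dimethyl-3-[(3S,9R,9aS)-3-[(2S,4S)-4-methyl-5-oxooxolan-2-yl]octahydro-1H-pyrrolo[1,2-a]azepin-9-yl]hexahydrofuro[3,2-b]furan-5-one | C[C@@H]1O[C@H]2[C@H](OC(=O)[C@H]2C)[C@@H]1[C@H]1CCCCN2[C@H]1CC[C@H]2[C@@H]1C[C@H](C)C(=O)O1 | target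

**Step count and risks**

Total step count: 17. Longest linear sequence: 15 steps (steps 1–4 and 7–17).

The three steps most likely to fail:

Step 15 (key step). What may go wrong: poor facial selectivity at the Cγ radical, escape into cation chemistry (hydride shift, capture by the lactam oxygen), or sluggish radical addition to the inductively deactivated alkene. The fallback sets out from 23 and comes back at 26. Ozonolysis of the vinyl group (O3, CH2Cl2/MeOH, −78 °C; Me2S) should give the C3 carbaldehyde F1. A Barbier addition of ethyl 2-(bromomethyl)acrylate mediated by In (THF/H2O), with the metal chelated between the aldehyde and lactam oxygens so that attack is anti to ring C2 (threo), should give the hydroxy ester F2. This closes with p-TsOH to the α-methylene-γ-butyrolactone F3. Hydrogenation (H2, Rh/Al2O3, EtOAc) should add hydrogen anti to the Cγ substituent and give 26 with the cis methyl group.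

Step 7. What may go wrong: slow conjugate addition to the β-branched chiral nitroalkene, mismatched double stereodifferentiation, or epimerization next to the aldehyde before reduction. The fallback sets out from 10 (with 8) and comes back at 13. Saponification (LiOH, THF/H2O) should give (3S)-3-(benzyloxy)butanoic acid F4. Carbodiimide coupling with (4R)-4-benzyl-1,3-oxazolidin-2-one should give the imide F5. The chlorotitanium enolate of F5 (TiCl4, i-Pr2NEt, CH2Cl2, −78 °C) should add to nitroalkene 8 under auxiliary control to give the adduct F6. Reductive removal of the auxiliary (LiBH4, THF/MeOH) should give 13.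

Step 14. What may go wrong: equilibration of the C6' centre (enolization or retro-oxa-Michael and re-addition) to the convex-methyl epimer, or γ-epimerization of the butenolide under base. The fallback sets out from 21 and comes back at 23. After the same debenzylation, cyclization with a full equivalent of DBU at room temperature is driven deliberately to the thermodynamic cis-fused lactone F7 (C6' methyl on the convex face). Its lithium enolate (LiN(SiMe3)2, THF, −78 °C; the lactone α-CH is more acidic than the lactam α-CH2) is then added to 2,6-di-tert-butylphenol, which should deliver the proton to the convex face and return 23.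

Further compounds
F1 | step 15 | (3S,9R,9aS)-9-[(2S,3R,3aR,6S,6aR)-2,6-dimethyl-5-oxohexahydrofuro[3,2-b]furan-3-yl]-5-oxooctahydro-1H-pyrrolo[1,2-a]azepine-3-carbaldehyde | C[C@@H]1O[C@H]2[C@H](OC(=O)[C@H]2C)[C@@H]1[C@H]1CCCC(=O)N2[C@H]1CC[C@H]2C=O
F2 | step 15 | ethyl (4S)-4-[(3S,9R,9aS)-9-[(2S,3R,3aR,6S,6aR)-2,6-dimethyl-5-oxohexahydrofuro[3,2-b]furan-3-yl]-5-oxooctahydro-1H-pyrrolo[1,2-a]azepin-3-yl]-4-hydroxy-2-methylidenebutanoate | C[C@@H]1O[C@H]2[C@H](OC(=O)[C@H]2C)[C@@H]1[C@H]1CCCC(=O)N2[C@H]1CC[C@H]2[C@@H](O)CC(=C)C(=O)OCC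
F3 | step 15 | (2S,3R,3aR,6S,6aR)-2,6-dimethyl-3-[(3S,9R,9aS)-3-[(2S)-4-methylidene-5-oxooxolan-2-yl]-5-oxooctahydro-1H-pyrrolo[1,2-a]azepin-9-yl]hexahydrofuro[3,2-b]furan-5-one | C[C@@H]1O[C@H]2[C@H](OC(=O)[C@H]2C)[C@@H]1[C@H]1CCCC(=O)N2[C@H]1CC[C@H]2[C@@H]1CC(=C)C(=O)O1
F4 | step 7 | (3S)-3-(benzyloxy)butanoic acid | C[C@H](OCc1ccccc1)CC(=O)O
F5 | step 7 | (4R)-4-benzyl-3-[(3S)-3-(benzyloxy)butanoyl]-1,3-oxazolidin-2-one | C[C@H](OCc1ccccc1)CC(=O)N1[C@H](Cc2ccccc2)COC1=O
F6 | step 7 | tert-butyl (2S,5S)-2-[(2S,3R,4S)-4-(benzyloxy)-3-[(4R)-4-benzyl-2-oxo-1,3-oxazolidine-3-carbonyl]-1-nitropentan-2-yl]-5-ethenylpyrrolidine-1-carboxylate | C[C@H](OCc1ccccc1)[C@H](C(=O)N1[C@H](Cc2ccccc2)COC1=O)[C@@H](C[N+](=O)[O-])[C@@H]1CC[C@@H](C=C)N1C(=O)OC(C)(C)C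
F7 | step 14 | (2S,3R,3aR,6R,6aR)-3-[(3S,9R,9aS)-3-ethenyl-5-oxooctahydro-1H-pyrrolo[1,2-a]azepin-9-yl]-2,6-dimethylhexahydrofuro[3,2-b]furan-5-one (C6' epimer of 23) | C[C@@H]1O[C@H]2[C@H](OC(=O)[C@@H]2C)[C@@H]1[C@H]1CCCC(=O)N2[C@H]1CC[C@H]2C=C
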